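**Retrosynthetic overview**
1. Oxepane last: C3–O–C16 ether from a C16 triflate. Oxonane before it: C6–C7 by intramolecular B-alkyl Suzuki–Miyaura coupling, C8–C9 by allylation of the C9 oxocarbenium ion of a γ-lactol (tetrahydrofuran C1/C2/O/C9/C10).
2. Cyclohexane (C1, C10–C14) by a (3+3) ring enlargement: butane-2,3-dione (C13–C12–C11 plus C20) is inserted into the C10–C14 bond of a cyclopropane (C1, C10, C14) fused to the γ-lactone, forming C13–C14 (homo-Michael) and C10–C11 (aldol).
3. Enabling feature: C10 and C14 are 1,3-related through the ring-fusion carbon C1; C10 is alpha to C9 (lactone level, acceptor side) and C14 carries the C15 alkenyl group (donor side); C11 is a tertiary carbinol next to oxygenated C12, the aldol/enolate retron of a 1,2-diketone.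
4. Cyclopropane lactone from a copper-carbene cyclopropanation of a (Z)-dienyl diazomalonate; C3 from (R)-lactic acid (dioxolanone alkylation), C2 by transfer hydrogenation of an ynone.
5. Ring order: cyclopropane + γ-lactone → cyclohexane → tetrahydrofuran (lactol allylation) → oxonane → oxepane.

Key step: step 10

Numbering remark: eunicellane numbers are used: cyclohexane C1, C10–C14; tetrahydrofuran C1, C2, O, C9, C10; oxonane completed by C3–C8; oxepane oxygen joins C3 and C16; C15 carries C16 and methyl C17; C18 is the methyl on C3, C19 the methylene on C7, C20 the methyl on C11.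
Assumption: dioxolanone 1 (pivalaldehyde acetal of (R)-lactic acid) is taken as purchasable; it is otherwise one step from (R)-lactic acid.

Step 1
Reactants: 1 (2R,5R)-2-tert-butyl-5-methyl-1,3-dioxolan-4-one; 2 allyl bromide
Product: 3 (2R,5S)-5-allyl-2-tert-butyl-5-methyl-1,3-dioxolan-4-one
Conditions: LiN(i-Pr)2, THF, −78 °C; then 2, −78 → −30 °C
Reagents that add atoms: 2 allyl bromide, C=CCBr
Why: The lithium enolate of the lactic acid dioxolanone is alkylated anti to the tert-butyl group (self-regeneration of stereocentres), which sets the quaternary carbon that becomes C3.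

Step 2
Reactants: 3 (2R,5S)-5-allyl-2-tert-butyl-5-methyl-1,3-dioxolan-4-one
Product: 4 (2S)-2-hydroxy-N-methoxy-N,2-dimethylpent-4-enamide
Conditions: MeNHOMe·HCl, i-PrMgCl, THF, −20 → 0 °C
Reagents that add atoms: N,O-dimethylhydroxylamine hydrochloride, CNOC.Cl
Why: Aminolysis of the activated acylal ester by the magnesium amide should give the Weinreb amide and release pivalaldehyde without touching the stereocentre.

Step 3
Reactants: 4 (2S)-2-hydroxy-N-methoxy-N,2-dimethylpent-4-enamide
Product: 5 (2S)-N-methoxy-N,2-dimethyl-2-(triethylsilyloxy)pent-4-enamide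
Conditions: Et3SiOTf, 2,6-lutidine, CH2Cl2, 0 °C
Reagents that add atoms: triethylsilyl trifluoromethanesulfonate, CC[Si](CC)(CC)OS(=O)(=O)C(F)(F)F
Why: A silyl triflate silylates the hindered tertiary alcohol, which must be masked before the carbene and oxocarbenium steps.

Step 4
Reactants: 5 (2S)-N-methoxy-N,2-dimethyl-2-(triethylsilyloxy)pent-4-enamide; 6 2-methylbut-1-en-3-yne
Product: 7 (6S)-2,6-dimethyl-6-(triethylsilyloxy)nona-1,8-dien-3-yn-5-one
Conditions: 6, n-BuLi, THF, −78 °C; then 5, −78 → 0 °C; NH4Cl (aq)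
Reagents that add atoms: 6 2-methylbut-1-en-3-yne, C=C(C)C#C
Why: Weinreb ketone synthesis, in which the chelated tetrahedral intermediate prevents over-addition of the lithium acetylide.

Step 5
Reactants: 7 (6S)-2,6-dimethyl-6-(triethylsilyloxy)nona-1,8-dien-3-yn-5-one
Product: 8 (5S,6S)-2,6-dimethyl-6-(triethylsilyloxy)nona-1,8-dien-3-yn-5-ol
Conditions: RuCl[(R,R)-TsDPEN](p-cymene) (2 mol %), i-PrOH, 25 °C
Reagents that add atoms: none
Why: Noyori asymmetric transfer hydrogenation of an ynone, in which the (R,R) catalyst should deliver hydride under reagent control to give the (S)-carbinol that becomes C2.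

Step 6
Reactants: 8 (5S,6S)-2,6-dimethyl-6-(triethylsilyloxy)nona-1,8-dien-3-yn-5-ol
Product: 9 (3Z,5S,6S)-2,6-dimethyl-6-(triethylsilyloxy)nona-1,3,8-trien-5-ol
Conditions: Zn dust activated with Cu(OAc)2 and AgNO3, MeOH/H2O, 40 °C
Reagents that add atoms: none
Why: Boland reduction of the conjugated enyne is cis-selective and leaves isolated alkenes alone, and the Z geometry later places the isopropenyl group endo on the cyclopropane.

Step 7
Reactants: 9 (3Z,5S,6S)-2,6-dimethyl-6-(triethylsilyloxy)nona-1,3,8-trien-5-ol; 10 3-tert-butoxy-3-oxopropanoic acid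
Product: 11 tert-butyl (3Z,5S,6S)-2,6-dimethyl-6-(triethylsilyloxy)nona-1,3,8-trien-5-yl malonate
Conditions: DCC, DMAP (cat.), CH2Cl2, 0 → 25 °C
Reagents that add atoms: 10 3-tert-butoxy-3-oxopropanoic acid, CC(C)(C)OC(=O)CC(=O)O
Why: Steglich esterification of the only free (secondary) hydroxyl.

Step 8
Reactants: 11 tert-butyl (3Z,5S,6S)-2,6-dimethyl-6-(triethylsilyloxy)nona-1,3,8-trien-5-yl malonate
Product: 12 tert-butyl (3Z,5S,6S)-2,6-dimethyl-6-(triethylsilyloxy)nona-1,3,8-trien-5-yl 2-diazomalonate
Conditions: 4-acetamidobenzenesulfonyl azide, DBU, MeCN, 0 → 25 °C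
Reagents that add atoms: 4-acetamidobenzenesulfonyl azide, CC(=O)Nc1ccc(cc1)S(=O)(=O)N=[N+]=[N-]
Why: Regitz diazo transfer to the acidic malonate methylene.

Step 9
Reactants: 12 tert-butyl (3Z,5S,6S)-2,6-dimethyl-6-(triethylsilyloxy)nona-1,3,8-trien-5-yl 2-diazomalonate
Product: 13 tert-butyl 2-oxo-6-endo-(prop-1-en-2-yl)-4-[(2S)-2-(triethylsilyloxy)pent-4-en-2-yl]-3-oxabicyclo[3.1.0]hexane-1-carboxylate (side chain anti to the cyclopropane)
Conditions: [Cu(MeCN)4]PF6 (5 mol %), ClCH2CH2Cl, 60 °C, slow addition of 12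
Reagents that add atoms: none
Why: Intramolecular copper-carbene cyclopropanation of the proximal Z-alkene (five-membered lactone) is stereospecific, so the isopropenyl group ends endo on C14, and allylic 1,3-strain in the Z-allylic ester places the C2 side chain anti to the new ring, which sets C1 and C10.

Step 10
Reactants: 13 cyclopropane lactone ester; 14 butane-2,3-dione
Product: 16 cis-fused lactone cyclohexanone (10-CO2t-Bu; 11-OH and 11-CH3; 12-oxo; 14-isopropenyl), via ring-opened diketone enolate 15 (not isolated)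
Conditions: 14 (4 equiv, slow addition), 2-tert-butyl-1,1,3,3-tetramethylguanidine (0.3 equiv), MeCN, 0 → 25 °C
Reagents that add atoms: 14 butane-2,3-dione, CC(=O)C(C)=O
Why: Proposed new method: The guanidinium enolate of 14 should open the doubly activated cyclopropane at C14 by SN2 attack anti to the C10–C14 bond (homo-Michael addition, inversion at C14) to give the stabilised C10 enolate 15, which adds to the distal acetyl carbonyl C11 in a 6-(enolexo)-exo-trig aldol, so that three carbons are inserted into the C10–C14 bond and the cyclopropane is enlarged to the cyclohexane. The closest known reactions are homo-conjugate additions of stabilised enolates to 1-alkoxycarbonyl-3-oxabicyclo[3.1.0]hexan-2-ones and (3+3) ring-opening/aldol annulations of donor–acceptor cyclopropanes with mercaptoacetaldehyde; a 1,2-diketone as all-carbon partner has not been shown. C14 is fixed by inversion at the endo-isopropenyl carbon, C10 by the tether from C1, which brings C11 to the enolate face cis to C14 (cis ring fusion), and C11 by a non-chelated chair transition state with the methyl group equatorial and the alkoxide axial, anti to the C9 carbonyl. Attack at C14 rather than at C1 or at the alkene terminus C16 is secured because only the C10–C14 bond overlaps with both carbonyl π systems of the bicyclic lactone ester and C14 is allylic. Closure on C11 rather than on C12 (five-membered ring) relies on the reversibility of the aldol, the cyclohexanone ketol being the expected thermodynamic product; only catalytic base is needed because the alkoxide of 16 deprotonates 14.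

Step 11
Reactants: 16 cis-fused lactone cyclohexanone
Product: 19 cis-fused lactone with H on C10 (11-OSiEt3; 12-oxo), via bis-silylated ester 17 (not isolated), via carboxylic acid 18 (not isolated)
Conditions: Et3SiOTf (3 equiv), 2,6-lutidine, CH2Cl2, 0 → 25 °C; NaHCO3 (aq) work-up; then toluene, 100 °C
Reagents that add atoms: triethylsilyl trifluoromethanesulfonate, CC[Si](CC)(CC)OS(=O)(=O)C(F)(F)F
Why: The silyl triflate silylates the tertiary aldol hydroxyl (blocking retro-aldol) and cleaves the tert-butyl ester with loss of isobutene, the silyl ester is hydrolysed on work-up, and the malonic half-acid loses CO2 through a cyclic transition state with protonation of the enol on the convex face to keep the cis ring fusion.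

Step 12
Reactants: 19 cis-fused lactone with H on C10
Product: 20 lactol (C9–OH, both anomers) with 12-OH cis to 11-OSiEt3
Conditions: i-Bu2AlH (2.3 equiv), CH2Cl2, −78 °C; KNaC4H4O6 (aq) work-up
Reagents that add atoms: none
Why: The lactone should stop at the lactol (stable aluminium hemiacetal at −78 °C) while hydride adds to the C12 ketone anti to the axial C11–OSiEt3 bond (polar Felkin–Anh control, the silyl ether shields the other face), which sets C12 with its oxygen cis to O11.

Step 13
Reactants: 20 lactol; 21 (2-bromoallyl)trimethylsilane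
Product: 22 2,5-cis tetrahydrofuran carrying CH2C(Br)=CH2 on C9 (12-OH free)
Conditions: 21 (4 equiv), BF3·OEt2, CH2Cl2/MeCN, −78 → −30 °C
Reagents that add atoms: 21 (2-bromoallyl)trimethylsilane, C=C(Br)C[Si](C)(C)C
Why: Hosomi–Sakurai allylation of the five-membered oxocarbenium ion should occur on the convex face, anti to the C10 and C1 substituents of the cis-fused bicycle, which sets C9 with C8 cis to the C2 side chain.

Step 14
Reactants: 22 bromoallyl tetrahydrofuran; 23 octanoyl chloride
Product: 24 12-octanoate of 22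
Conditions: 23, pyridine, DMAP, CH2Cl2, 25 °C
Reagents that add atoms: 23 octanoyl chloride, CCCCCCCC(=O)Cl
Why: DMAP-catalysed acylation of the only free hydroxyl (C12).

Step 15
Reactants: 24 12-octanoate
Product: 27 tricyclic primary alcohol (oxonane closed; 16-OH; 3- and 11-OSiEt3), via bis-borane 25 (not isolated), via cyclised C16-borane 26 (not isolated)
Conditions: 9-BBN (2.1 equiv), THF, 0 → 25 °C; then Pd(dppf)Cl2 (10 mol %), AsPh3, Cs2CO3, DMF/THF/H2O, 40 °C, high dilution; then H2O2, NaH2PO4/Na2HPO4 buffer (pH 7), 0 °C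
Reagents that add atoms: hydrogen peroxide, OO
Why: 9-BBN adds to both terminal alkenes (the 2-bromoalkene is inert), the unbranched C6 borane closes the oxonane by intramolecular B-alkyl Suzuki–Miyaura coupling with the C7 bromide on the face it shares with C9 (the branched C16 borane transmetalates more slowly and would have to bridge the opposite face), and oxidation turns the C16–B bond into the alcohol, C15 being set in the hydroboration by borane approach anti to C1 in the rotamer with C14–H eclipsing the alkene.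

Step 16
Reactants: 27 tricyclic primary alcohol
Product: 28 triol (3-OH, 11-OH, 16-OH)
Conditions: HF·pyridine, pyridine, THF, 0 → 25 °C
Reagents that add atoms: none
Why: Buffered fluoride cleaves both tertiary triethylsilyl ethers under non-basic conditions that leave the octanoate and the exocyclic alkene untouched.

Step 17
Reactants: 28 triol
Product: 30 CNP0286133.1, via primary triflate 29 (not isolated)
Conditions: Tf2O (1.1 equiv), 2,6-lutidine, CH2Cl2, −78 → 0 °C
Reagents that add atoms: none
Why: Selective triflation of the primary C16 hydroxyl followed by intramolecular Williamson-type displacement by the tertiary C3 hydroxyl closes the oxepane (7-exo-tet), the hindered C11 hydroxyl being unable to reach C16.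

**Compound list**
1 | (2R,5R)-2-tert-butyl-5-methyl-1,3-dioxolan-4-one | CC(C)(C)[C@@H]1O[C@H](C)C(=O)O1 | starting material
2 | allyl bromide | C=CCBr | starting material
3 | (2R,5S)-5-allyl-2-tert-butyl-5-methyl-1,3-dioxolan-4-one | CC(C)(C)[C@@H]1O[C@](CC=C)(C)C(=O)O1 | intermediate
4 | (2S)-2-hydroxy-N-methoxy-N,2-dimethylpent-4-enamide | C=CC[C@](C)(O)C(=O)N(C)OC | intermediate
5 | (2S)-N-methoxy-N,2-dimethyl-2-(triethylsilyloxy)pent-4-enamide | C=CC[C@](C)(O[Si](CC)(CC)CC)C(=O)N(C)OC | intermediate
6 | 2-methylbut-1-en-3-yne | C=C(C)C#C | starting material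
7 | (6S)-2,6-dimethyl-6-(triethylsilyloxy)nona-1,8-dien-3-yn-5-one | C=CC[C@](C)(O[Si](CC)(CC)CC)C(=O)C#CC(C)=C | intermediate
8 | (5S,6S)-2,6-dimethyl-6-(triethylsilyloxy)nona-1,8-dien-3-yn-5-ol | C=CC[C@](C)(O[Si](CC)(CC)CC)[C@@H](O)C#CC(C)=C | intermediate
9 | (3Z,5S,6S)-2,6-dimethyl-6-(triethylsilyloxy)nona-1,3,8-trien-5-ol | C=CC[C@](C)(O[Si](CC)(CC)CC)[C@@H](O)/C=C\C(C)=C | intermediate
10 | 3-tert-butoxy-3-oxopropanoic acid (mono-tert-butyl malonate) | CC(C)(C)OC(=O)CC(=O)O | starting material
11 | tert-butyl (3Z,5S,6S)-2,6-dimethyl-6-(triethylsilyloxy)nona-1,3,8-trien-5-yl malonate | CC(C)(C)OC(=O)CC(=O)O[C@@H](/C=C\C(C)=C)[C@](C)(CC=C)O[Si](CC)(CC)CC | intermediate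
12 | tert-butyl (3Z,5S,6S)-2,6-dimethyl-6-(triethylsilyloxy)nona-1,3,8-trien-5-yl 2-diazomalonate | CC(C)(C)OC(=O)C(=[N+]=[N-])C(=O)O[C@@H](/C=C\C(C)=C)[C@](C)(CC=C)O[Si](CC)(CC)CC | intermediate
13 | tert-butyl 2-oxo-6-endo-(prop-1-en-2-yl)-4-[(2S)-2-(triethylsilyloxy)pent-4-en-2-yl]-3-oxabicyclo[3.1.0]hexane-1-carboxylate, side chain anti to the cyclopropane (bicycle C1 = C10, C5 = C1, C6 = C14, C4 = C2) | O=C1O[C@H]([C@](C)(CC=C)O[Si](CC)(CC)CC)[C@H]2[C@@H](C(C)=C)[C@@]12C(=O)OC(C)(C)C | intermediate
14 | butane-2,3-dione | CC(=O)C(C)=O | starting material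
15 | ring-opened γ-lactone tert-butyl ester carrying on C1 the 2-methyl-5,6-dioxohept-1-en-3-yl chain (C14, C13, C12, C11, C20); present in the flask as its C10 enolate | O=C1O[C@H]([C@](C)(CC=C)O[Si](CC)(CC)CC)[C@@H]([C@@H](CC(=O)C(C)=O)C(C)=C)C1C(=O)OC(C)(C)C | intermediate
16 | C9 γ-lactone cis-fused at C1/C10 to the cyclohexanone: 10-CO2t-Bu, 11-OH and 11-CH3 (OH cis to the ester), 12-oxo, 14-isopropenyl trans to C2 | O=C1O[C@H]([C@](C)(CC=C)O[Si](CC)(CC)CC)[C@@H]2[C@@]1(C(=O)OC(C)(C)C)[C@@](C)(O)C(=O)C[C@H]2C(C)=C | intermediate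
17 | as 16 with 11-OSiEt3 and a triethylsilyl ester on C10 | O=C1O[C@H]([C@](C)(CC=C)O[Si](CC)(CC)CC)[C@@H]2[C@@]1(C(=O)O[Si](CC)(CC)CC)[C@@](C)(O[Si](CC)(CC)CC)C(=O)C[C@H]2C(C)=C | intermediate
18 | as 17 with the free carboxylic acid on C10 | O=C1O[C@H]([C@](C)(CC=C)O[Si](CC)(CC)CC)[C@@H]2[C@@]1(C(=O)O)[C@@](C)(O[Si](CC)(CC)CC)C(=O)C[C@H]2C(C)=C | intermediate
19 | cis-fused lactone with H on C10, 11-OSiEt3, 12-oxo | O=C1O[C@H]([C@](C)(CC=C)O[Si](CC)(CC)CC)[C@@H]2[C@H]1[C@@](C)(O[Si](CC)(CC)CC)C(=O)C[C@H]2C(C)=C | intermediate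
20 | lactol (C9–OH, both anomers) with 12-OH cis to 11-OSiEt3 | OC1O[C@H]([C@](C)(CC=C)O[Si](CC)(CC)CC)[C@@H]2[C@H]1[C@@](C)(O[Si](CC)(CC)CC)[C@@H](O)C[C@H]2C(C)=C | intermediate
21 | (2-bromoallyl)trimethylsilane | C=C(Br)C[Si](C)(C)C | starting material
22 | 2,5-cis tetrahydrofuran with CH2C(Br)=CH2 on C9, 12-OH free | C=C(Br)C[C@@H]1O[C@H]([C@](C)(CC=C)O[Si](CC)(CC)CC)[C@@H]2[C@H]1[C@@](C)(O[Si](CC)(CC)CC)[C@@H](O)C[C@H]2C(C)=C | intermediate
23 | octanoyl chloride | CCCCCCCC(=O)Cl | starting material
24 | 12-octanoate of 22 | C=C(Br)C[C@@H]1O[C@H]([C@](C)(CC=C)O[Si](CC)(CC)CC)[C@@H]2[C@H]1[C@@](C)(O[Si](CC)(CC)CC)[C@@H](OC(=O)CCCCCCC)C[C@H]2C(C)=C | intermediate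
25 | bis-borane with 9-BBN on C6 and on C16 | C=C(Br)C[C@@H]1O[C@H]([C@](C)(CCCB3C4CCCC3CCC4)O[Si](CC)(CC)CC)[C@@H]2[C@H]1[C@@](C)(O[Si](CC)(CC)CC)[C@@H](OC(=O)CCCCCCC)C[C@H]2[C@@H](C)CB5C6CCCC5CCC6 | intermediate
26 | oxonane closed (C6–C7), 9-BBN still on C16 | C=C1CCC[C@](C)(O[Si](CC)(CC)CC)[C@H]2O[C@@H](C1)[C@H]1[C@@H]2[C@H]([C@@H](C)CB3C4CCCC3CCC4)C[C@H](OC(=O)CCCCCCC)[C@]1(C)O[Si](CC)(CC)CC | intermediate
27 | tricyclic primary alcohol: 16-OH, 3- and 11-OSiEt3, 12-octanoate, 7-methylene | C=C1CCC[C@](C)(O[Si](CC)(CC)CC)[C@H]2O[C@@H](C1)[C@H]1[C@@H]2[C@H]([C@@H](C)CO)C[C@H](OC(=O)CCCCCCC)[C@]1(C)O[Si](CC)(CC)CC | intermediate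
28 | triol: 3-OH, 11-OH, 16-OH | C=C1CCC[C@](C)(O)[C@H]2O[C@@H](C1)[C@H]1[C@@H]2[C@H]([C@@H](C)CO)C[C@H](OC(=O)CCCCCCC)[C@]1(C)O | intermediate
29 | C16 triflate of 28 | C=C1CCC[C@](C)(O)[C@H]2O[C@@H](C1)[C@H]1[C@@H]2[C@H]([C@@H](C)COS(=O)(=O)C(F)(F)F)C[C@H](OC(=O)CCCCCCC)[C@]1(C)O | intermediate
30 | CNP0286133.1 | C=C1CCC[C@]2(C)OC[C@H](C)[C@@H]3C[C@H](OC(=O)CCCCCCC)[C@](C)(O)[C@@H]4[C@H]3[C@@H]2O[C@H]4C1 | target

**Step count**
Total steps: 17. Longest linear sequence: 17 steps (1 → 30).

**Steps most likely to fail**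

1. Step 10 (Proposed new method). The ring opening may lose to SN2′ attack at C16 or to self-condensation of 14. The aldol may close on C12, and facial selectivity at C11 may be low. Fallback, from 13: 14 is converted with Me3SiCl and Et3N into its silyl enol ether 3-(trimethylsilyloxy)but-3-en-2-one F1. Sc(OTf)3-catalysed ring opening of 13 by F1 (the known opening of donor–acceptor cyclopropanes by enol silanes, with inversion at C14) should give, after desilylation on work-up, the neutral diketone 15, which is isolated. A separate amine-base aldol cyclisation of 15 (known intramolecular aldol of a 1,3-dicarbonyl onto a 1,2-diketone) comes back to the route at 16.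

2. Step 15. The nine-membered ring closure may lose to oligomerisation or to coupling of the branched C16 borane. Facial selectivity in the hydroboration of the isopropenyl group is the weakest stereochemical prediction of the route; the rotamer argument is not secure and may favour the C15 epimer. Fallback, from 24: double hydroboration with diisopinocampheylborane (enantiomer chosen to reinforce the wanted face at C15) and oxidation should give the C6,C16-diol F4. HF·pyridine removes both silyl ethers to give the tetraol F5. Tf2O with 2,6-lutidine, then Bu4NI, closes the oxepane by attack of the C3 hydroxyl on activated C16 and turns activated C6 into the primary iodide, the oxepane iodide F6. Insertion of Zn (LiCl, THF) into the C–I bond and intramolecular Negishi coupling with the 2-bromoalkene (Pd(PPh3)4) comes back to the route at 30.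

3. Step 12. Hydride may add to the C12 ketone from the silyl ether face (poor facial selectivity), and the lactone may be over-reduced. Fallback, from 19: if the reduction gives the C12-epimeric lactol F2, it is taken through the allylation of step 13 unchanged to the C12-epimeric alcohol F3. Mitsunobu esterification of F3 with octanoic acid (PPh3, DIAD) inverts C12 and comes back to the route at 24.

**Further compounds**
F1 | step 10 | 3-(trimethylsilyloxy)but-3-en-2-one | C=C(O[Si](C)(C)C)C(C)=O
F2 | step 12 | C12 epimer of lactol 20 | OC1O[C@H]([C@](C)(CC=C)O[Si](CC)(CC)CC)[C@@H]2[C@H]1[C@@](C)(O[Si](CC)(CC)CC)[C@H](O)C[C@H]2C(C)=C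
F3 | step 12 | C12 epimer of alcohol 22 | C=C(Br)C[C@@H]1O[C@H]([C@](C)(CC=C)O[Si](CC)(CC)CC)[C@@H]2[C@H]1[C@@](C)(O[Si](CC)(CC)CC)[C@H](O)C[C@H]2C(C)=C
F4 | step 15 | C6,C16-diol from 24 (vinyl bromide, silyl ethers and octanoate kept) | C=C(Br)C[C@@H]1O[C@H]([C@](C)(CCCO)O[Si](CC)(CC)CC)[C@@H]2[C@H]1[C@@](C)(O[Si](CC)(CC)CC)[C@@H](OC(=O)CCCCCCC)C[C@H]2[C@@H](C)CO
F5 | step 15 | tetraol (3-OH, 11-OH, 6-OH, 16-OH) | C=C(Br)C[C@@H]1O[C@H]([C@](C)(CCCO)O)[C@@H]2[C@H]1[C@@](C)(O)[C@@H](OC(=O)CCCCCCC)C[C@H]2[C@@H](C)CO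
F6 | step 15 | oxepane iodide (C6–I, 2-bromoallyl on C9) | ICCC[C@]2(C)OC[C@H](C)[C@@H]3C[C@H](OC(=O)CCCCCCC)[C@](C)(O)[C@@H]4[C@H]3[C@@H]2O[C@H]4CC(Br)=C
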